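**Plan**

- Retrosynthesis: ring C is cut first at C4a–C4, C4–C3 and O1–C2, giving an iodoresorcinol, CO and a ring B alkyne. Then follow the Cγ–O coumarate ester, the ring B aryl–alkyne bond, the Cα–aryl bond and the Cβ–O aryl ether.
- Enabling feature: ring C is a 4-pyranone. Its C4 carbonyl is a CO unit, C2 and C3 are the two carbons of a terminal alkyne on ring B, and O1 with C4a belong to an ortho-iodophenol. Because ring A is 5,7-dioxygenated, that iodophenol is the mirror-symmetric 2-iodo-5-silyloxyresorcinol, so either hydroxyl can close ring C and the other remains as the 5-OH.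
- Forward order: glycerate → aryl ether on the ring B bromide → aldehyde → guaiacyl addition → silylation → alkyne → Cγ coumarate → rings C and A attached last by carbonylative annulation → global desilylation.
- Stereochemistry: Cβ (S) comes from methyl (R)-glycerate by Mitsunobu inversion. Cα (R) comes from Felkin–Anh (anti) addition of the guaiacyl Grignard reagent under 1,2-induction from Cβ. The E alkene is bought in with p-coumaric acid.

Key step: step 15

Remark: the chain carbons are called Cα (benzylic carbinol), Cβ (aryloxy-bearing carbon) and Cγ (CH2O). The target SMILES corresponds to (αR,βS), the erythro (anti) isomer. Flavone positions keep their usual numbers.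

**Route**

Step 1
Reactants: 1 methyl (R)-2,2-dimethyl-1,3-dioxolane-4-carboxylate
Product: 2 methyl (R)-2,3-dihydroxypropanoate
Conditions: Dowex 50W (H+ form), MeOH/H2O (9:1), rt
Reagents that add atoms: none
Why: Acid-catalysed hydrolysis of the isopropylidene acetal (acetonide cleavage) releases the diol, methanol as co-solvent makes any transesterification of the methyl ester degenerate, and the stereocentre is not touched.

Step 2
Reactants: 2 methyl (R)-2,3-dihydroxypropanoate
Product: 3 methyl (R)-3-(tert-butyldimethylsilyloxy)-2-hydroxypropanoate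
Conditions: TBSCl (1.05 equiv), imidazole, CH2Cl2, 0 °C
Reagents that add atoms: tert-butyldimethylsilyl chloride, CC(C)(C)[Si](C)(C)Cl
Why: Sterically controlled silylation takes the primary hydroxyl, because the secondary hydroxyl is hindered and deactivated by the adjacent ester.

Step 3
Reactants: 3 methyl (R)-3-(tert-butyldimethylsilyloxy)-2-hydroxypropanoate; 4 4-bromo-2,6-dimethoxyphenol
Product: 5 methyl (S)-2-(4-bromo-2,6-dimethoxyphenoxy)-3-(tert-butyldimethylsilyloxy)propanoate
Conditions: PPh3, DIAD, THF, 0 °C → rt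
Reagents that add atoms: none
Why: Mitsunobu etherification, in which the phenol displaces the oxyphosphonium group of the α-hydroxy ester in an SN2 step, so the (R) carbinol centre is inverted to the (S) aryl ether that becomes Cβ.

Step 4
Reactants: 5 methyl (S)-2-(4-bromo-2,6-dimethoxyphenoxy)-3-(tert-butyldimethylsilyloxy)propanoate
Product: 6 (S)-2-(4-bromo-2,6-dimethoxyphenoxy)-3-(tert-butyldimethylsilyloxy)propanal
Conditions: i-Bu2AlH (1.1 equiv), CH2Cl2, −78 °C; MeOH, then aq. potassium sodium tartrate (KNaC4H4O6); used crude at once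
Reagents that add atoms: none
Why: Partial ester reduction at −78 °C stops at the aldehyde because the α-aryloxy group stabilises the tetrahedral aluminium hemiacetal until work-up, and immediate use without chromatography should keep the α-stereocentre from epimerising.

Step 5
Reactants: 7 4-bromo-2-methoxyphenol
Product: 8 (4-bromo-2-methoxyphenoxy)triisopropylsilane
Conditions: TIPSCl, imidazole, DMF, rt
Reagents that add atoms: triisopropylsilyl chloride, CC(C)[Si](Cl)(C(C)C)C(C)C
Why: Standard phenol silylation, giving a bulky aryl silyl ether that tolerates magnesium insertion and the later basic steps.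

Step 6
Reactants: 6 (S)-2-(4-bromo-2,6-dimethoxyphenoxy)-3-(tert-butyldimethylsilyloxy)propanal; 8 (4-bromo-2-methoxyphenoxy)triisopropylsilane
Product: 10 (1R,2S)-2-(4-bromo-2,6-dimethoxyphenoxy)-3-(tert-butyldimethylsilyloxy)-1-[3-methoxy-4-(triisopropylsilyloxy)phenyl]propan-1-ol, via arylmagnesium bromide 9 (not isolated)
Conditions: 8 (1.6 equiv), Mg turnings, I2 (cat.), THF, 50 °C; then 6, THF, −78 → −40 °C; aq. NH4Cl
Reagents that add atoms: none
Why: Grignard addition to an α-aryloxy aldehyde under Felkin–Anh (polar) control, in which the aryl group attacks anti to the C–OAr bond and past the small hydrogen instead of the CH2OTBS group, so the new Cα centre should form as (R), anti (erythro) to Cβ, while the weakly donating aryloxy and silyloxy oxygens in THF give little chelation and the ring B bromide does not exchange with an arylmagnesium reagent at low temperature.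

Step 7
Reactants: 10 (1R,2S)-2-(4-bromo-2,6-dimethoxyphenoxy)-3-(tert-butyldimethylsilyloxy)-1-[3-methoxy-4-(triisopropylsilyloxy)phenyl]propan-1-ol
Product: 11 (1R,2S)-2-(4-bromo-2,6-dimethoxyphenoxy)-1,3-bis(tert-butyldimethylsilyloxy)-1-[3-methoxy-4-(triisopropylsilyloxy)phenyl]propane
Conditions: TBSOTf, 2,6-lutidine, CH2Cl2, −78 → 0 °C
Reagents that add atoms: tert-butyldimethylsilyl trifluoromethanesulfonate, CC(C)(C)[Si](C)(C)OS(=O)(=O)C(F)(F)F
Why: Silylation with a silyl triflate and 2,6-lutidine is reactive enough for the hindered secondary benzylic alcohol and non-acidic, so the benzylic centre is not ionised.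

Step 8
Reactants: 11 (1R,2S)-2-(4-bromo-2,6-dimethoxyphenoxy)-1,3-bis(tert-butyldimethylsilyloxy)-1-[3-methoxy-4-(triisopropylsilyloxy)phenyl]propane
Product: 12 (1R,2S)-1,3-bis(tert-butyldimethylsilyloxy)-2-{2,6-dimethoxy-4-[(trimethylsilyl)ethynyl]phenoxy}-1-[3-methoxy-4-(triisopropylsilyloxy)phenyl]propane
Conditions: ethynyltrimethylsilane (3 equiv), PdCl2(PPh3)2 (5 mol %), CuI (10 mol %), Et3N/DMF, 80 °C, sealed tube
Reagents that add atoms: ethynyltrimethylsilane, C#C[Si](C)(C)C
Why: Sonogashira coupling of an aryl bromide that has no ortho substituent, on a substrate that carries only silyl and aryl ethers, all inert to the palladium/copper/amine system.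

Step 9
Reactants: 12 (1R,2S)-1,3-bis(tert-butyldimethylsilyloxy)-2-{2,6-dimethoxy-4-[(trimethylsilyl)ethynyl]phenoxy}-1-[3-methoxy-4-(triisopropylsilyloxy)phenyl]propane
Product: 13 (1R,2S)-1,3-bis(tert-butyldimethylsilyloxy)-2-(4-ethynyl-2,6-dimethoxyphenoxy)-1-[3-methoxy-4-(triisopropylsilyloxy)phenyl]propane
Conditions: K2CO3 (0.3 equiv), MeOH/THF, rt
Reagents that add atoms: none
Why: Base-catalysed methanolysis of the alkynyl C–Si bond (protodesilylation) is far faster than attack on the alkyl TBS ethers or on the hindered, electron-rich aryl TIPS ether.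

Step 10
Reactants: 13 (1R,2S)-1,3-bis(tert-butyldimethylsilyloxy)-2-(4-ethynyl-2,6-dimethoxyphenoxy)-1-[3-methoxy-4-(triisopropylsilyloxy)phenyl]propane
Product: 14 (2S,3R)-3-(tert-butyldimethylsilyloxy)-2-(4-ethynyl-2,6-dimethoxyphenoxy)-3-[3-methoxy-4-(triisopropylsilyloxy)phenyl]propan-1-ol
Conditions: HF·pyridine, pyridine, THF, 0 °C
Reagents that add atoms: none
Why: Selective desilylation with buffered HF·pyridine, in which the primary TBS ether is cleaved much faster than the hindered secondary benzylic TBS ether, and acidic fluoride leaves the aryl TIPS ether in place.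

Step 11
Reactants: 15 (E)-4-hydroxycinnamic acid (p-coumaric acid)
Product: 17 (E)-4-(triisopropylsilyloxy)cinnamic acid, via bis-silylated coumarate 16 (not isolated)
Conditions: TIPSCl (2.3 equiv), imidazole, DMF, rt; then AcOH/THF/H2O, rt → 40 °C
Reagents that add atoms: triisopropylsilyl chloride, CC(C)[Si](Cl)(C(C)C)C(C)C
Why: Exhaustive silylation followed by selective hydrolysis, since a silyl ester is cleaved by aqueous acetic acid far faster than an aryl silyl ether, leaving the free acid with the phenol masked and the E alkene unchanged.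

Step 12
Reactants: 14 (2S,3R)-3-(tert-butyldimethylsilyloxy)-2-(4-ethynyl-2,6-dimethoxyphenoxy)-3-[3-methoxy-4-(triisopropylsilyloxy)phenyl]propan-1-ol; 17 (E)-4-(triisopropylsilyloxy)cinnamic acid
Product: 18 (2S,3R)-3-(tert-butyldimethylsilyloxy)-2-(4-ethynyl-2,6-dimethoxyphenoxy)-3-[3-methoxy-4-(triisopropylsilyloxy)phenyl]propyl (E)-3-[4-(triisopropylsilyloxy)phenyl]prop-2-enoate
Conditions: EDC·HCl, DMAP, CH2Cl2, 0 °C → rt
Reagents that add atoms: none
Why: Steglich esterification (carbodiimide activation with DMAP as acyl-transfer catalyst) of the only free hydroxyl, the primary Cγ–OH, under neutral conditions that leave the silyl ethers, the alkyne and both stereocentres alone.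

Step 13
Reactants: 19 phloroglucinol (benzene-1,3,5-triol)
Product: 20 5-(triisopropylsilyloxy)benzene-1,3-diol
Conditions: 19 (3 equiv), TIPSCl (1 equiv), imidazole, DMF, 0 °C → rt
Reagents that add atoms: triisopropylsilyl chloride, CC(C)[Si](Cl)(C(C)C)C(C)C
Why: Statistical monosilylation of a symmetric triol, in which the excess of water-soluble phloroglucinol keeps the silyl chloride from reacting twice and is washed out afterwards.

Step 14
Reactants: 20 5-(triisopropylsilyloxy)benzene-1,3-diol
Product: 21 2-iodo-5-(triisopropylsilyloxy)benzene-1,3-diol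
Conditions: I2 (1.05 equiv), NaHCO3, THF/H2O, 0 °C
Reagents that add atoms: iodine, [I][I]
Why: Electrophilic aromatic iodination with I2 and NaHCO3, which on resorcinols takes the position between the two hydroxyls, here also the only position not flanked by the bulky silyloxy group.

Step 15
Reactants: 18 (2S,3R)-3-(tert-butyldimethylsilyloxy)-2-(4-ethynyl-2,6-dimethoxyphenoxy)-3-[3-methoxy-4-(triisopropylsilyloxy)phenyl]propyl (E)-3-[4-(triisopropylsilyloxy)phenyl]prop-2-enoate; 21 2-iodo-5-(triisopropylsilyloxy)benzene-1,3-diol (1.3 equiv)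
Product: 24 (2S,3R)-3-(tert-butyldimethylsilyloxy)-2-{4-[5-hydroxy-4-oxo-7-(triisopropylsilyloxy)-4H-chromen-2-yl]-2,6-dimethoxyphenoxy}-3-[3-methoxy-4-(triisopropylsilyloxy)phenyl]propyl (E)-3-[4-(triisopropylsilyloxy)phenyl]prop-2-enoate (tetrasilyl ether of the target), via ortho-hydroxyaryl ynone 22 (not isolated), via diethylamino enaminone 23 (not isolated)
Conditions: PdCl2(PPh3)2 (5 mol %), CO (10 atm), Et2NH/THF, 70 °C
Reagents that add atoms: carbon monoxide, [C-]#[O+]
Why: The divalent palladium precatalyst is reduced in the flask to zerovalent palladium, which inserts into the C–I bond of 21; migratory insertion of CO gives an aroylpalladium iodide, the terminal alkyne of 18 is deprotonated by diethylamine and transferred to palladium without copper, and reductive elimination releases ynone 22 with C4a–C4 and C4–C3 formed. Diethylamine then adds to the ynone to give enaminone 23, and one of the two equivalent ortho-hydroxyls attacks the amine-bearing carbon in a 6-endo oxa-Michael addition followed by loss of diethylamine, which forms O1–C2 and closes ring C as the 4-pyranone; the closest known reaction type is the palladium-catalysed carbonylative coupling and annulation of ortho-iodophenols with terminal alkynes in secondary amines to give flavones. No stereocentre is created, and Cα and Cβ are remote from the reacting atoms and not epimerisable in diethylamine. Three selectivities are needed: CO insertion before alkynylation (secured by CO pressure, the absence of copper and the electron-rich aryl group, which migrates to CO readily), 6-endo over 5-exo closure (secured by the enaminone, whose amine-bearing carbon is the only electrophilic site), and reaction at the C–I bond alone (18 carries no halide and its β-aryl acrylate is a poor Heck acceptor under CO). The mirror symmetry of 21 removes any regiochemical question, since either hydroxyl can close the ring and the other becomes the hydrogen-bonded 5-OH. The weakly basic, fluoride-free medium should leave the silyl ethers and the coumarate in place, and loss of an aryl silyl group here would not matter because step 16 removes them all.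

Step 16
Reactants: 24 tetrasilyl ether of the target
Product: 25 (2S,3R)-3-hydroxy-2-[4-(5,7-dihydroxy-4-oxo-4H-chromen-2-yl)-2,6-dimethoxyphenoxy]-3-(4-hydroxy-3-methoxyphenyl)propyl (E)-3-(4-hydroxyphenyl)prop-2-enoate (CNP0264527.1)
Conditions: Bu4NF (6 equiv), AcOH (6 equiv), THF, 0 °C → rt
Reagents that add atoms: none
Why: Fluoride-induced cleavage of all four silyl ethers (the three aryl TIPS ethers fast, the benzylic TBS ether more slowly), with acetic acid keeping the medium from turning basic so that the coumarate neither migrates nor is cleaved and the p-hydroxybenzylic Cα centre is not ionised.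

**Compound list**

1 | methyl (R)-2,2-dimethyl-1,3-dioxolane-4-carboxylate | COC(=O)[C@H]1COC(C)(C)O1 | starting material
2 | methyl (R)-2,3-dihydroxypropanoate | COC(=O)[C@H](O)CO | intermediate
3 | methyl (R)-3-(tert-butyldimethylsilyloxy)-2-hydroxypropanoate | COC(=O)[C@H](O)CO[Si](C)(C)C(C)(C)C | intermediate
4 | 4-bromo-2,6-dimethoxyphenol | COc1cc(Br)cc(OC)c1O | starting material
5 | methyl (S)-2-(4-bromo-2,6-dimethoxyphenoxy)-3-(tert-butyldimethylsilyloxy)propanoate | COC(=O)[C@@H](Oc1c(OC)cc(Br)cc1OC)CO[Si](C)(C)C(C)(C)C | intermediate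
6 | (S)-2-(4-bromo-2,6-dimethoxyphenoxy)-3-(tert-butyldimethylsilyloxy)propanal | O=C[C@@H](Oc1c(OC)cc(Br)cc1OC)CO[Si](C)(C)C(C)(C)C | intermediate
7 | 4-bromo-2-methoxyphenol | COc1cc(Br)ccc1O | starting material
8 | (4-bromo-2-methoxyphenoxy)triisopropylsilane | COc1cc(Br)ccc1O[Si](C(C)C)(C(C)C)C(C)C | intermediate
9 | [3-methoxy-4-(triisopropylsilyloxy)phenyl]magnesium bromide (formed in the flask, not isolated) | COc1cc([Mg]Br)ccc1O[Si](C(C)C)(C(C)C)C(C)C | intermediate
10 | (1R,2S)-2-(4-bromo-2,6-dimethoxyphenoxy)-3-(tert-butyldimethylsilyloxy)-1-[3-methoxy-4-(triisopropylsilyloxy)phenyl]propan-1-ol | COc1cc([C@@H](O)[C@H](CO[Si](C)(C)C(C)(C)C)Oc2c(OC)cc(Br)cc2OC)ccc1O[Si](C(C)C)(C(C)C)C(C)C | intermediate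
11 | (1R,2S)-2-(4-bromo-2,6-dimethoxyphenoxy)-1,3-bis(tert-butyldimethylsilyloxy)-1-[3-methoxy-4-(triisopropylsilyloxy)phenyl]propane | COc1cc([C@@H](O[Si](C)(C)C(C)(C)C)[C@H](CO[Si](C)(C)C(C)(C)C)Oc2c(OC)cc(Br)cc2OC)ccc1O[Si](C(C)C)(C(C)C)C(C)C | intermediate
12 | (1R,2S)-1,3-bis(tert-butyldimethylsilyloxy)-2-{2,6-dimethoxy-4-[(trimethylsilyl)ethynyl]phenoxy}-1-[3-methoxy-4-(triisopropylsilyloxy)phenyl]propane | COc1cc([C@@H](O[Si](C)(C)C(C)(C)C)[C@H](CO[Si](C)(C)C(C)(C)C)Oc2c(OC)cc(C#C[Si](C)(C)C)cc2OC)ccc1O[Si](C(C)C)(C(C)C)C(C)C | intermediate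
13 | (1R,2S)-1,3-bis(tert-butyldimethylsilyloxy)-2-(4-ethynyl-2,6-dimethoxyphenoxy)-1-[3-methoxy-4-(triisopropylsilyloxy)phenyl]propane | COc1cc([C@@H](O[Si](C)(C)C(C)(C)C)[C@H](CO[Si](C)(C)C(C)(C)C)Oc2c(OC)cc(C#C)cc2OC)ccc1O[Si](C(C)C)(C(C)C)C(C)C | intermediate
14 | (2S,3R)-3-(tert-butyldimethylsilyloxy)-2-(4-ethynyl-2,6-dimethoxyphenoxy)-3-[3-methoxy-4-(triisopropylsilyloxy)phenyl]propan-1-ol | COc1cc([C@@H](O[Si](C)(C)C(C)(C)C)[C@H](CO)Oc2c(OC)cc(C#C)cc2OC)ccc1O[Si](C(C)C)(C(C)C)C(C)C | intermediate
15 | (E)-4-hydroxycinnamic acid (p-coumaric acid) | O=C(O)/C=C/c1ccc(O)cc1 | starting material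
16 | triisopropylsilyl (E)-4-(triisopropylsilyloxy)cinnamate (formed in the flask, not isolated) | CC(C)[Si](OC(=O)/C=C/c1ccc(O[Si](C(C)C)(C(C)C)C(C)C)cc1)(C(C)C)C(C)C | intermediate
17 | (E)-4-(triisopropylsilyloxy)cinnamic acid | O=C(O)/C=C/c1ccc(O[Si](C(C)C)(C(C)C)C(C)C)cc1 | intermediate
18 | (2S,3R)-3-(tert-butyldimethylsilyloxy)-2-(4-ethynyl-2,6-dimethoxyphenoxy)-3-[3-methoxy-4-(triisopropylsilyloxy)phenyl]propyl (E)-3-[4-(triisopropylsilyloxy)phenyl]prop-2-enoate | COc1cc([C@@H](O[Si](C)(C)C(C)(C)C)[C@H](COC(=O)/C=C/c2ccc(O[Si](C(C)C)(C(C)C)C(C)C)cc2)Oc2c(OC)cc(C#C)cc2OC)ccc1O[Si](C(C)C)(C(C)C)C(C)C | intermediate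
19 | phloroglucinol (benzene-1,3,5-triol) | Oc1cc(O)cc(O)c1 | starting material
20 | 5-(triisopropylsilyloxy)benzene-1,3-diol | Oc1cc(O)cc(O[Si](C(C)C)(C(C)C)C(C)C)c1 | intermediate
21 | 2-iodo-5-(triisopropylsilyloxy)benzene-1,3-diol | Oc1cc(O[Si](C(C)C)(C(C)C)C(C)C)cc(O)c1I | intermediate
22 | ortho-hydroxyaryl ynone: (2S,3R)-3-(tert-butyldimethylsilyloxy)-2-{4-[3-(2,6-dihydroxy-4-triisopropylsilyloxyphenyl)-3-oxoprop-1-ynyl]-2,6-dimethoxyphenoxy}-3-[3-methoxy-4-(triisopropylsilyloxy)phenyl]propyl (E)-4-(triisopropylsilyloxy)cinnamate (formed in the flask, not isolated) | COc1cc([C@@H](O[Si](C)(C)C(C)(C)C)[C@H](COC(=O)/C=C/c2ccc(O[Si](C(C)C)(C(C)C)C(C)C)cc2)Oc2c(OC)cc(C#CC(=O)c3c(O)cc(O[Si](C(C)C)(C(C)C)C(C)C)cc3O)cc2OC)ccc1O[Si](C(C)C)(C(C)C)C(C)C | intermediate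
23 | diethylamino enaminone: the adduct of diethylamine to the ynone of 22, with NEt2 on the carbon attached to ring B, alkene geometry not defined (formed in the flask, not isolated) | COc1cc([C@@H](O[Si](C)(C)C(C)(C)C)[C@H](COC(=O)/C=C/c2ccc(O[Si](C(C)C)(C(C)C)C(C)C)cc2)Oc2c(OC)cc(C(=CC(=O)c3c(O)cc(O[Si](C(C)C)(C(C)C)C(C)C)cc3O)N(CC)CC)cc2OC)ccc1O[Si](C(C)C)(C(C)C)C(C)C | intermediate
24 | tetrasilyl ether of the target: (2S,3R)-3-(tert-butyldimethylsilyloxy)-2-{4-[5-hydroxy-4-oxo-7-(triisopropylsilyloxy)-4H-chromen-2-yl]-2,6-dimethoxyphenoxy}-3-[3-methoxy-4-(triisopropylsilyloxy)phenyl]propyl (E)-3-[4-(triisopropylsilyloxy)phenyl]prop-2-enoate | COc1cc([C@@H](O[Si](C)(C)C(C)(C)C)[C@H](COC(=O)/C=C/c2ccc(O[Si](C(C)C)(C(C)C)C(C)C)cc2)Oc2c(OC)cc(-c3cc(=O)c4c(O)cc(O[Si](C(C)C)(C(C)C)C(C)C)cc4o3)cc2OC)ccc1O[Si](C(C)C)(C(C)C)C(C)C | intermediate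
25 | (2S,3R)-3-hydroxy-2-[4-(5,7-dihydroxy-4-oxo-4H-chromen-2-yl)-2,6-dimethoxyphenoxy]-3-(4-hydroxy-3-methoxyphenyl)propyl (E)-3-(4-hydroxyphenyl)prop-2-enoate (CNP0264527.1) | COc1cc([C@@H](O)[C@H](COC(=O)/C=C/c2ccc(O)cc2)Oc2c(OC)cc(-c3cc(=O)c4c(O)cc(O)cc4o3)cc2OC)ccc1O | target

**Step count and risks**

Total steps: 16. Longest linear sequence: 12 steps (steps 1–4, 6–10, 12, 15 and 16).

Steps most likely to fail:

1. Step 15 (carbonylative annulation). The aroylpalladium intermediate may be intercepted by diethylamine (aminocarbonylation), or alkynyl transfer may outrun CO insertion so that the alkyne couples directly and the phenol then closes a benzofuran. Protodeiodination of the electron-rich iodoresorcinol would add to the loss.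
 Fallback, setting out from alkyne 18 and returning at target 25, with the C4a–C4 bond bought in and no CO used:
 - Commercial 2,4,6-trihydroxybenzoic acid is peracetylated (Ac2O, pyridine) to 2,4,6-triacetoxybenzoic acid F1.
 - Oxalyl chloride with catalytic DMF converts it into 2,4,6-triacetoxybenzoyl chloride F2.
 - Acyl Sonogashira coupling of F2 with 18 (PdCl2(PPh3)2, CuI, Et3N, THF, rt) forms C4–C3 and gives ynone triacetate F3.
 - Diethylamine in THF cleaves the aryl acetates by aminolysis and adds to the ynone, and a freed ortho-hydroxyl closes ring C by the same 6-endo addition–elimination, giving 5,7-dihydroxyflavone trisilyl ether F4.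
 - The conditions of step 16 then remove the three remaining silyl groups to give 25.

2. Step 6 (Grignard addition). The α-aryloxy aldehyde may epimerise before or during the addition, and facial selectivity may be poor if a magnesium chelate through the aryloxy or methoxy oxygens competes with the Felkin–Anh pathway.
 Fallback, setting out from ester 5 and returning at alcohol 10, with Cα set by ketone reduction:
 - Ester 5 is converted with MeNHOMe·HCl and i-PrMgCl (THF, −20 °C) into Weinreb amide F5.
 - Arylmagnesium bromide 9 adds once to give aryl ketone F6.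
 - Zn(BH4)2 in Et2O at −20 °C reduces F6 through a zinc chelate between the ketone and the Cβ aryloxy oxygen, with hydride delivered from the face opposite the CH2OTBS group, which should give the anti alcohol 10.

3. Step 3 (Mitsunobu etherification). Capture of the activated glycerate by the hindered 2,6-dimethoxyphenol may be slow, allowing β-elimination or alkylation of the hydrazine dicarboxylate, and the stereochemical integrity of Cβ could be eroded.
 Fallback, setting out from hydroxy ester 3 and returning at aryl ether 5: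
 - Tf2O and 2,6-lutidine (CH2Cl2, −78 °C) give triflate F7.
 - The potassium phenoxide of 4 (K2CO3, MeCN, 0 °C → rt) displaces the triflate in a direct SN2 reaction with inversion, giving 5.

**Further compounds**

F1 | step 15 | 2,4,6-triacetoxybenzoic acid | CC(=O)Oc1cc(OC(C)=O)c(C(=O)O)c(OC(C)=O)c1
F2 | step 15 | 2,4,6-triacetoxybenzoyl chloride | CC(=O)Oc1cc(OC(C)=O)c(C(=O)Cl)c(OC(C)=O)c1
F3 | step 15 | ynone triacetate: (2S,3R)-3-(tert-butyldimethylsilyloxy)-2-{4-[3-(2,4,6-triacetoxyphenyl)-3-oxoprop-1-ynyl]-2,6-dimethoxyphenoxy}-3-[3-methoxy-4-(triisopropylsilyloxy)phenyl]propyl (E)-4-(triisopropylsilyloxy)cinnamate | COc1cc([C@@H](O[Si](C)(C)C(C)(C)C)[C@H](COC(=O)/C=C/c2ccc(O[Si](C(C)C)(C(C)C)C(C)C)cc2)Oc2c(OC)cc(C#CC(=O)c3c(OC(C)=O)cc(OC(C)=O)cc3OC(C)=O)cc2OC)ccc1O[Si](C(C)C)(C(C)C)C(C)C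
F4 | step 15 | 5,7-dihydroxyflavone trisilyl ether: compound 24 without the 7-O-triisopropylsilyl group | COc1cc([C@@H](O[Si](C)(C)C(C)(C)C)[C@H](COC(=O)/C=C/c2ccc(O[Si](C(C)C)(C(C)C)C(C)C)cc2)Oc2c(OC)cc(-c3cc(=O)c4c(O)cc(O)cc4o3)cc2OC)ccc1O[Si](C(C)C)(C(C)C)C(C)C
F5 | step 6 | (S)-2-(4-bromo-2,6-dimethoxyphenoxy)-3-(tert-butyldimethylsilyloxy)-N-methoxy-N-methylpropanamide | CON(C)C(=O)[C@@H](Oc1c(OC)cc(Br)cc1OC)CO[Si](C)(C)C(C)(C)C
F6 | step 6 | (S)-2-(4-bromo-2,6-dimethoxyphenoxy)-3-(tert-butyldimethylsilyloxy)-1-[3-methoxy-4-(triisopropylsilyloxy)phenyl]propan-1-one | COc1cc(C(=O)[C@H](CO[Si](C)(C)C(C)(C)C)Oc2c(OC)cc(Br)cc2OC)ccc1O[Si](C(C)C)(C(C)C)C(C)C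
F7 | step 3 | methyl (R)-3-(tert-butyldimethylsilyloxy)-2-(trifluoromethylsulfonyloxy)propanoate | COC(=O)[C@H](OS(=O)(=O)C(F)(F)F)CO[Si](C)(C)C(C)(C)C
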